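In larch, ash, maple and alder the ratio of [Rea] to [Sub] at the start is 1.20, so you have a little more Rea than one per Sub.

in all of them: Sub 0.050 M

|  | Rea | temperature | remark | time |
|---|---|---|---|---|
| autumn | 0.084 M | 5 °C | run made earlier |  |
| summer | 0.13 M | 55 °C | run made earlier |  |
| larch | 0.0600 M | 100 °C |  | 4.0 min |
| ash | 0.0600 M | 40 °C |  | 4.0 min |
| maple | 0.0600 M | 10 °C |  | 4.0 min |
| alder | 0.0600 M | 70 °C |  | 4.0 min |

* the flask with the highest amount of Sub.Rea, in percent of the Sub charged ("all alike" if they lie within 1.5 percentage points) (larch / ash / maple / alder / all alike)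
* final Sub.Rea, as a percentage of the Sub charged, in larch
* final Sub.Rea, as a percentage of the Sub charged, in ash
* final Sub.Rea, as a percentage of the Sub charged, in maple
* final Sub.Rea, as a percentage of the Sub charged, in alder

- autumn (time / min: Sub.Rea / %): 50.0: 29.0; 80.0: 23.6; 90.0: 24.5; 150: 20.2; 240: 21.0; 360: 18.0; 600: 19.4
- summer (time / min: Sub.Rea / %): 6.00: 4.1; 12.0: 0.6; 20.0: 0.2; 30.0: 0; 40.0: 0; 50.0: 0.3

(each reading ± 0.5 percentage points)

- the earlier runs were read with a standard deviation of 0.5 percentage points
- steps that have been proposed: 2 Rea -> Sdp; Rea + Sub.Rea -> Sdp2; Sub.Rea <-> Sdp3; Sub + Rea -> Sub.Rea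

Follow one Sub through such a flask. In the first instants it meets Rea and becomes Sub.Rea, and with no Sub.Rea yet standing, nothing can be lost. In the middle the new Sub.Rea stands at a fork: a Rea can take it to Sdp2, or it can pass by itself into Sdp3. Once Rea is used, Sdp3 is the door left open. So you want to know how long a Sub.Rea lasts against the time in the flask, and the runs give a reading of that.

The summer run falls from 4.1 % to 0.6 % between 6.00 min and 12.0 min, a half-life of 2.16 min. With 2.60 Rea per Sub charged, this is a pseudo-first-order reading, and its lower point lies close to the scatter of 0.5 percentage points. The autumn run is no such decay, because its readings level off from 150 min on, at a mean of 19.6 %. So there you read the part above that plateau: from the reading at 50.0 min to the mean of those at 80.0 min and 90.0 min, it gives a half-life of about 32.2 min, a rough reading given the scatter.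

Now draw a straight line through the logarithms of these half-lives, from 5 °C to 55 °C, and extend it. In larch at 100 °C that gives 0.191 min, and this number, the half-life of Sub.Rea at the flask's own temperature, is what I carry. Against 4.0 min it makes 21.0 half-lives in larch, 4.15 in alder and 0.822 in ash. It mixes both doors of the fork, sets a fall towards zero in the summer run beside a fall to a plateau in the autumn run, and is a long extrapolation, so I commit only to an order: ash on top, alder under it, larch far under both.

The forecast also names ash, but it differs from me on larch. It gives 29 % (17 % to 42 %) there, 35 % (25 % to 47 %) in ash, 24 % (12 % to 36 %) in maple and 33 % (22 % to 45 %) in alder, on the ground that “the hotter flasks lose more to Sdp3, side reactions and poorer selectivity”.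

The simulation puts ash highest, with 35.6 %, against 26.8 % in maple, 20.6 % in alder and 5.37 % in larch.

    2 Rea → Sdp (k = 0.180 L mol⁻¹ s⁻¹, Ea = 74.0 kJ mol⁻¹)
    Rea + Sub.Rea → Sdp2 (k = 2.00 L mol⁻¹ s⁻¹, Ea = 41.0 kJ mol⁻¹)
    Sub.Rea ⇌ Sdp3 (K = 7.30, k = 0.0380 s⁻¹, Ea = 99.0 kJ mol⁻¹, ΔH = −59.0 kJ mol⁻¹)
    Sub + Rea → Sub.Rea (k = 1.60 L mol⁻¹ s⁻¹, Ea = 38.0 kJ mol⁻¹)
    (constants at 100 °C)

The forecast and the flask part most widely on larch, at 29 % against 5.37 %. In larch the half-life of Sub.Rea by the forward step into Sdp3 alone is 0.30 min at 0.110 min, shorter than the run's 4.0 min, and at the end Sdp3 holds 39.0 % of the Sub charged, against 5.37 % as Sub.Rea. The carried half-life of 0.191 min is shorter still. Its count of 4.15 for alder lies below the 21.0 for larch, and alder holds more Sub.Rea than larch: 20.6 % at 4.00 min, falling to 1.01 % at 40.0 min.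

All runs were generated by integration with constants of no real substance; scatter was added.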